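The runs come from a simulation for substances that don't exist, and the scatter is random.

The easy mistake in a flask like this was to read the highest monomer in chains as a plateau: the eta run held 82.1% at 2.50 h but had dropped to 51.6% by 6.00 h. So I took the end state to be chains lost, not chains kept, and asked how fast that state is approached.

| flask | free monomer | pre-initiator | remark | time |
|---|---|---|---|---|
| eta | 28 mM | 10 mol% | run made earlier |  |
| epsilon | 44 mM | 10 mol% | run made earlier |  |
| flask | 20 mM | 10 mol% |  | 8.0 h |

| run | time / h | monomer in chains / % | free monomer / % |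
|---|---|---|---|
| eta | 0.833 | 21.6 | 80.0 |
| eta | 1.33 | 53.1 | 47.2 |
| eta | 1.50 | 60.7 | 38.0 |
| eta | 2.50 | 82.1 | 7.2 |
| eta | 3.00 | 81.5 | 1.3 |
| eta | 5.00 | 59.0 | 0.3 |
| eta | 6.00 | 51.6 | 1.1 |
| epsilon | 0.833 | 40.5 | 58.6 |
| epsilon | 1.33 | 70.1 | 23.5 |
| epsilon | 1.50 | 77.3 | 16.7 |
| epsilon | 2.50 | 74.7 | 2.0 |
| epsilon | 3.00 | 70.3 | 0.2 |
| epsilon | 5.00 | 40.2 | 0 |
| epsilon | 6.00 | 29.3 | 0 |

(standard deviation of a reading: 1 percentage point)

1. the moment within 8.0 h at which there is most monomer in chains
2. the amount of monomer in chains, in percent of the free monomer charged, at that time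

- the analysis behind the earlier runs scatters by 1 percentage point, standard deviation

I set the rates out as a ladder. On the fast rung, free monomer fell at 1.61 h⁻¹ in eta and 2.11 h⁻¹ in epsilon. On the slow rung, from 3.00 h to 6.00 h, monomer in chains fell at 0.152 h⁻¹ in eta and 0.292 h⁻¹ in epsilon. I took each rate per mM of c(free monomer) charged, averaged the two runs and scaled to the 20 mM of the flask. That gave an uptake of 1.05 h⁻¹ and 0.121 h⁻¹, my chain-loss constant, the pseudo-first-order rate of the late fall of monomer in chains at this loading. Uptake in the flask was thus about 8.68 times faster than loss, so I expected a high peak that then sank slowly.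

The forecast gave 3.4 h and 83%: “Extrapolating gives about 3.4 h and 83%”.

The flask peaked at 3.29 h with 80.5%; the forecast had stated no margin of its own, and both its values counted as right within the tolerance set for the questions.

    free monomer + initiator → living end + monomer in chains (k = 0.670 L mol⁻¹ min⁻¹)
    free monomer + living end → monomer in chains + living end, rate k2*[living end]*[free monomer] (k = 29.0 L mol⁻¹ min⁻¹)
    initiator + monomer in chains → initiator + over-reaction product (k = 1.80 L mol⁻¹ min⁻¹)
    pre-initiator → initiator (k = 0.0110 min⁻¹)

At 1.62 h the flask made monomer in chains 11.8 times faster than it used it up, and the peak came where making and using had drawn level. From 4.00 h to 8.00 h it fell from 78.2% to 49.5%, a rate of 0.114 h⁻¹ against the 0.121 h⁻¹ of my constant. For the same flask read at 5.0 h, the constant carries 78.2% forward to 69.3%; the computed amount is 71.1%.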